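(The data are calculated with made-up constants; scatter was added.)

**The aim.** The product is monomer in chains, and the teal flask, which is the flask asked about, has been followed for the first days.

- teal: free monomer 0.050 M; transfer agent 0.50 mM; protic impurity 0.050 M; initiator 2.5 mol%; the very flask that is asked about, followed so far
- flask: free monomer 0.050 M; transfer agent 0.500 mM; protic impurity 0.0500 M; initiator 2.5 mol%; time 10 d

teal run (percent of the free monomer charged)

| time / d | monomer in chains / % | free monomer / % |
|---|---|---|
| 0.167 | 1 | 77 |
| 0.500 | 10 | 55 |
| 0.833 | 13 | 41 |
| 1.25 | 16 | 29 |
| 1.67 | 14 | 21 |
| 2.50 | 20 | 14 |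
| 3.00 | 18 | 11 |

(readings scatter by 1.5 percentage points)

* average number of monomer units in a chain (chains begun, living or dead) at 10 d
* part of the free monomer that has reacted at 10 d

- the average divides the monomer in chains by the number of chains begun, living and dead together
- the earlier runs do not show the number of chains; that part of a forecast is a guess

**Two numbers.** At 3.00 d the teal flask has 11% of its free monomer left, so 89.0% has reacted, yet monomer in chains reads 18%.

**My reckoning.** I book the difference, 71.0% of the charge, as lost to the protic impurity, which is charged equimolar to the free monomer. That gives a reading of 0.254: the chain ratio, a selectivity factor, is monomer in chains per monomer lost. Carried to full conversion, it puts 20.2% of the charge in chains, and if each initiator begins one chain, dp is 8.09. If each transfer agent ends one chain, the surplus of initiator over transfer agent is 1.50% of the charge, and I take the chain ratio to follow that surplus over the protic impurity.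

**The forecast.** It gives dp 6.2 (3.5 to 9) and c 98.8% (97.3% to 99.8%), and says “Chains begun are a guess”. My dp is higher; its c I accept.

**The result.** The flask gives dp 14.3, above the forecast's range, and c 99.7%. It holds 23.7% of the charge in chains, over chains begun, living and dead, of 1.67%.

    free monomer + initiator → spent initiator (k = 1.54 L mol⁻¹ h⁻¹)
    free monomer + initiator → living end + monomer in chains (k = 3.09 L mol⁻¹ h⁻¹)
    living end + transfer agent → dead chain (kL = 101 L mol⁻¹ h⁻¹)
    free monomer + living end → monomer in chains + living end, rate k4*[living end]*[free monomer] (k = 19.5 L mol⁻¹ h⁻¹)
    protic impurity + free monomer → quenched substrate (k = 1.01 L mol⁻¹ h⁻¹)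

**The rates.** At 0.535 d quenching in this flask uses free monomer 3.1 times as fast as chain growth does. At 10.0 d this flask holds 75.1% of the charge as quenched substrate and 23.7% as monomer in chains.

**Second flask.** The neighbour charged with 0.030 M of free monomer has a surplus of 0.833% of its charge, in amount a third of the surplus in the teal flask, against the same protic impurity, so by my reckoning its chain ratio is 0.0845, giving 7.79% in chains and dp 3.12. Computed, that neighbour holds 10.4% in chains, with dp 6.45, higher than my dp.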